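## Retrosynthetic overview

1. The butenolide is attached last: sp3–sp2 Negishi coupling of the alkylzinc from iodide 28 (C12) with 3-bromofuran-2(5H)-one 32 (C13), the lactone ring coming ready-made from furfural.
2. The 8(17)-methylene comes from a C8 ketone carried as a dioxolane; C12–I comes from a PhMe2Si group (Fleming–Tamao, then iodination).
3. Ring A is closed onto ring B by an intramolecular aldol condensation of keto aldehyde 19 (C4–C5 bond); deconjugative C4-methylation and OH-directed hydrogenation then set C4 and the cis C5–H.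
4. Ring B is quinone monoketal 2: a Cu-catalysed asymmetric conjugate addition sets C9, and two alkylations of the C10 enolate set the quaternary C10.
5. Ring order: ring B (from the arene of 1), then ring A (aldol), then the butenolide (coupled on at the end).

Assumption: the SMILES is taken literally, i.e. 5-H cis to the C10 methyl (cis-decalin, 4R,5R,9R,10S); the phosphoramidite in step 3 is assumed to show the same facial sense as with cyclohex-2-enone, and its enantiomer (equally available) is used if the sense proves opposite.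

Labdane numbering is used for the carbocycle (C19 = CH2O on C4, C18 = 4-Me, C20 = 10-Me, C11/C12 = side chain, C17 = methylene). α is the face that carries the 10-Me; in the target the 9-chain, 5-H and 19-CH2O are α and 18-Me is β.

## Route

Step 1
Reactants: 1 4-(2-hydroxyethoxy)phenol
Product: 2 1,4-dioxaspiro[4.5]deca-6,9-dien-8-one
Conditions: PhI(OAc)2, MeCN, 0 °C → rt
Reagents that add atoms: none
Why: Oxidative dearomatisation; the phenoxonium ion made by the iodine(III) reagent is trapped by the tethered alcohol to give the spiroketal dienone.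

Step 2
Reactants: 3 dimethyl(phenyl)(vinyl)silane
Product: 6 [2-(dimethylphenylsilyl)ethyl][(trimethylsilyl)methyl]zinc, via alkyl(diethyl)borane 4 (not isolated), via ethyl(alkyl)zinc 5 (not isolated)
Conditions: Et2BH (from BH3·SMe2/Et3B), 0 °C → rt; Et2Zn (2 equiv), 0 °C; Zn(CH2SiMe3)2 (0.5 equiv), then Et3B and Et2Zn removed in vacuo; PhMe solution
Reagents that add atoms: diethylzinc, CC[Zn]CC; bis[(trimethylsilyl)methyl]zinc, C[Si](C)(C)C[Zn]C[Si](C)(C)C
Why: Knochel hydroboration/boron–zinc exchange: the dialkylborane puts boron on the terminal carbon of the vinylsilane, Et2Zn moves the alkyl group to zinc, and ligand redistribution with Zn(CH2SiMe3)2 while the volatile Et3B and Et2Zn are pumped off leaves the mixed diorganozinc, in which Me3SiCH2 is a non-transferable group.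

Step 3
Reactants: 2 1,4-dioxaspiro[4.5]deca-6,9-dien-8-one; 6 [2-(dimethylphenylsilyl)ethyl][(trimethylsilyl)methyl]zinc
Product: 8 (R)-10-[2-(dimethylphenylsilyl)ethyl]-1,4-dioxaspiro[4.5]dec-6-en-8-one, via zinc enolate 7 (not isolated)
Conditions: Cu(OTf)2 (2.5 mol%), (R,S,S)-binaphthyl bis(1-phenylethyl)phosphoramidite (5 mol%), PhMe, −25 °C; aq. NH4Cl
Reagents that add atoms: none
Why: Feringa-type Cu/phosphoramidite asymmetric conjugate addition desymmetrises the dienone and sets C9 (chain on the α face); only the silylethyl group is transferred from the mixed zinc reagent, and the zinc enolate is not an acceptor, so only one arm reacts.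

Step 4
Reactants: 8 (R)-10-[2-(dimethylphenylsilyl)ethyl]-1,4-dioxaspiro[4.5]dec-6-en-8-one
Product: 10 (9S,10S)-9-methyl-10-[2-(dimethylphenylsilyl)ethyl]-1,4-dioxaspiro[4.5]dec-6-en-8-one, via lithium enolate 9 (not isolated)
Conditions: LDA, THF, −78 °C; MeI, −78 → −30 °C
Reagents that add atoms: iodomethane, CI
Why: α′-Enolate alkylation; C10 is the only enolisable position (the other α-carbon is vinylic, the γ-carbon is the ketal), and the methyl enters trans to the chain, a centre that is re-enolised in step 8.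

Step 5
Reactants: 11 but-3-yn-1-ol
Product: 12 4-(benzyloxy)but-1-yne
Conditions: NaH, BnBr, cat. Bu4NI, THF, 0 °C → rt
Reagents that add atoms: benzyl bromide, BrCc1ccccc1
Why: Williamson ether synthesis; the alkoxide forms selectively because the alkyne C–H is far less acidic.

Step 6
Reactants: 12 4-(benzyloxy)but-1-yne
Product: 14 5-(benzyloxy)pent-2-yn-1-ol, via lithium acetylide 13 (not isolated)
Conditions: n-BuLi, THF, −78 °C; (CH2O)n, −78 °C → rt; aq. NH4Cl
Reagents that add atoms: formaldehyde (as paraformaldehyde), C=O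
Why: Acetylide addition to formaldehyde gives the propargylic alcohol.

Step 7
Reactants: 14 5-(benzyloxy)pent-2-yn-1-ol
Product: 15 benzyl 5-bromopent-3-yn-1-yl ether
Conditions: CBr4, PPh3, CH2Cl2, 0 °C
Reagents that add atoms: carbon tetrabromide, BrC(Br)(Br)Br
Why: Appel bromination of a primary propargylic alcohol under neutral conditions.

Step 8
Reactants: 10 (9S,10S)-9-methyl-10-[2-(dimethylphenylsilyl)ethyl]-1,4-dioxaspiro[4.5]dec-6-en-8-one; 15 benzyl 5-bromopent-3-yn-1-yl ether
Product: 17 (9S,10S)-9-[5-(benzyloxy)pent-2-yn-1-yl]-9-methyl-10-[2-(dimethylphenylsilyl)ethyl]-1,4-dioxaspiro[4.5]dec-6-en-8-one, via lithium enolate 16 (not isolated)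
Conditions: LDA, THF, −78 °C; DMPU, 15, −78 → 0 °C
Reagents that add atoms: none
Why: Enolate alkylation; A(1,2) strain with the enolate methyl puts the C9 chain pseudoaxial, so the slim propargylic bromide enters from the opposite (β) face and the quaternary C10 carries its methyl cis to the C9 chain.

Step 9
Reactants: 17 quaternary enone
Product: 18 6-[2-(dimethylphenylsilyl)ethyl]-7-(5-hydroxypentyl)-7-methyl-1,4-dioxaspiro[4.5]decan-8-one
Conditions: H2 (1 atm), 10% Pd/C, EtOH, rt
Reagents that add atoms: none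
Why: Catalytic hydrogenation saturates the alkyne and the enone C=C and hydrogenolyses the benzyl ether in one operation; ketone, dioxolane and arylsilane are inert.

Step 10
Reactants: 18 hydroxy ketone
Product: 20 bicyclic enal 8,8-ethylenedioxy-12-(dimethylphenylsilyl)-13,14,15,16,17,18-hexanorlabd-4-en-19-al, via keto aldehyde 19 (not isolated)
Conditions: TEMPO (cat.), PhI(OAc)2, CH2Cl2, rt; then pyrrolidine (0.5 equiv), PhMe, 4 Å MS, 60 °C
Reagents that add atoms: none
Why: TEMPO/BAIB oxidation, then intramolecular aldol condensation: the aldehyde enamine (C4) attacks the ring-B ketone (C5) in the only six-membered mode, and dehydration gives the conjugated enal, closing ring A.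

Step 11
Reactants: 20 bicyclic enal
Product: 22 8,8-ethylenedioxy-12-(dimethylphenylsilyl)-13,14,15,16,17-pentanorlabd-5-en-19-ol (18-Me β; 19-CH2OH α), via α-methyl aldehyde 21 (not isolated)
Conditions: t-BuOK, MeI, THF, −20 → 0 °C; then MeOH, NaBH4, 0 °C
Reagents that add atoms: iodomethane, CI
Why: Deconjugative α-alkylation of the dienolate (γ-deprotonation at C6); MeI attacks C4 anti to the axial 10-Me, so the formyl carbon (C19) ends cis to the 10-Me, and NaBH4 reduces the non-enolisable aldehyde in the same pot.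

Step 12
Reactants: 22 Δ5 homoallylic alcohol
Product: 23 8,8-ethylenedioxy-12-(dimethylphenylsilyl)-13,14,15,16,17-pentanorlabdan-19-ol with 5-H α (cis-fused)
Conditions: H2 (1 atm), [Ir(cod)(PCy3)(py)]PF6 (10 mol%), CH2Cl2, rt
Reagents that add atoms: none
Why: Crabtree hydroxyl-directed hydrogenation; iridium bound to the 19-OH delivers H2 to the α face of the 5,6-alkene, which sets 5-H cis to the 10-Me (cis ring fusion).

Step 13
Reactants: 23 cis-decalin alcohol
Product: 24 19-acetoxy-8,8-ethylenedioxy-12-(dimethylphenylsilyl)-13,14,15,16,17-pentanorlabdane (cis-fused)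
Conditions: Ac2O, pyridine, DMAP (cat.), CH2Cl2, rt
Reagents that add atoms: acetic anhydride, CC(=O)OC(C)=O
Why: DMAP-catalysed acylation of the neopentyl primary alcohol installs the acetate of the target.

Step 14
Reactants: 24 silyl acetate
Product: 25 19-acetoxy-8,8-ethylenedioxy-13,14,15,16,17-pentanorlabdan-12-ol
Conditions: KBr, AcOOH, NaOAc, AcOH, 0 °C → rt
Reagents that add atoms: peracetic acid, CC(=O)OO
Why: One-pot Fleming–Tamao oxidation (ipso-bromodesilylation of the phenyl group, then peracid-induced C→O shift); no alkene is present yet and the buffered medium spares acetate and dioxolane.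

Step 15
Reactants: 25 primary alcohol
Product: 26 19-acetoxy-8,8-ethylenedioxy-12-iodo-13,14,15,16,17-pentanorlabdane
Conditions: I2, PPh3, imidazole, CH2Cl2, 0 °C → rt
Reagents that add atoms: iodine, II
Why: Appel-type (Garegg–Samuelsson) iodination of the unhindered primary alcohol; doing it before the ketal is removed avoids a γ-hydroxy ketone.

Step 16
Reactants: 26 iodo ketal
Product: 28 19-acetoxy-12-iodo-13,14,15,16-tetranorlabd-8(17)-ene (cis-fused), via iodo ketone 27 (not isolated)
Conditions: PPTS (cat.), acetone–H2O, 45 °C; then Zn/CH2Br2/TiCl4 (Lombardo reagent), THF–CH2Cl2, 0 °C → rt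
Reagents that add atoms: dibromomethane, BrCBr
Why: Mild ketal hydrolysis followed at once by non-basic Takai–Lombardo methylenation, so the epimerisable C9 next to the ketone is not exposed to base; acetate and alkyl iodide are tolerated.

Step 17
Reactants: 29 furfural
Product: 30 furan-2(5H)-one
Conditions: 30% H2O2, HCO2H, Me2NCH2CH2OH (cat.), CH2Cl2–H2O, reflux
Reagents that add atoms: hydrogen peroxide, OO
Why: Baeyer–Villiger oxidation of the aldehyde by performic acid, hydrolysis of the formate and amine-mediated isomerisation to the conjugated butenolide.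

Step 18
Reactants: 30 furan-2(5H)-one
Product: 31 trans-3,4-dibromodihydrofuran-2(3H)-one (racemic)
Conditions: Br2, CH2Cl2, 0 °C → rt
Reagents that add atoms: bromine, BrBr
Why: Anti addition of bromine to the butenolide double bond.

Step 19
Reactants: 31 trans-3,4-dibromodihydrofuran-2(3H)-one
Product: 32 3-bromofuran-2(5H)-one
Conditions: Et3N, Et2O, 0 °C
Reagents that add atoms: none
Why: E1cB dehydrobromination removes the acidic α-H and the β-bromide, leaving the α-bromo butenolide.

Step 20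
Reactants: 28 iodo alkene; 32 3-bromofuran-2(5H)-one
Product: 34 (4R,5R,9R,10S)-19-acetoxylabda-8(17),13-dien-16,15-olide (cis-fused; the target), via alkylzinc iodide 33 (not isolated)
Conditions: Zn dust, LiCl, THF, 35 °C; then 32, Pd(OAc)2 (3 mol%), SPhos (6 mol%), THF, rt
Reagents that add atoms: none
Why: Knochel zinc insertion into the primary iodide, then Negishi sp3–sp2 cross-coupling with the α-bromo butenolide forms C12–C13; acetate, exocyclic alkene and lactone tolerate the organozinc.

## Compound list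

1 | 4-(2-hydroxyethoxy)phenol | OCCOc1ccc(O)cc1 | starting material
2 | 1,4-dioxaspiro[4.5]deca-6,9-dien-8-one | O=C1C=CC2(OCCO2)C=C1 | intermediate
3 | dimethyl(phenyl)(vinyl)silane | C=C[Si](C)(C)c1ccccc1 | starting material
4 | diethyl[2-(dimethylphenylsilyl)ethyl]borane | CCB(CC)CC[Si](C)(C)c1ccccc1 | intermediate (not isolated)
5 | ethyl[2-(dimethylphenylsilyl)ethyl]zinc | CC[Zn]CC[Si](C)(C)c1ccccc1 | intermediate (not isolated)
6 | [2-(dimethylphenylsilyl)ethyl][(trimethylsilyl)methyl]zinc | C[Si](C)(C)C[Zn]CC[Si](C)(C)c1ccccc1 | intermediate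
7 | (trimethylsilylmethyl)zinc enolate of 8 (O–Zn on C5, C5=C10) | C[Si](C)(C)C[Zn]OC1=C[C@H](CC[Si](C)(C)c2ccccc2)C2(OCCO2)C=C1 | intermediate (not isolated)
8 | (R)-10-[2-(dimethylphenylsilyl)ethyl]-1,4-dioxaspiro[4.5]dec-6-en-8-one | O=C1C=CC2(OCCO2)[C@@H](CC[Si](C)(C)c3ccccc3)C1 | intermediate
9 | lithium enolate of 8 | [Li]OC1=C[C@H](CC[Si](C)(C)c2ccccc2)C2(OCCO2)C=C1 | intermediate (not isolated)
10 | (9S,10S)-9-methyl-10-[2-(dimethylphenylsilyl)ethyl]-1,4-dioxaspiro[4.5]dec-6-en-8-one (methyl trans to chain) | O=C1C=CC2(OCCO2)[C@@H](CC[Si](C)(C)c3ccccc3)[C@@H]1C | intermediate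
11 | but-3-yn-1-ol | C#CCCO | starting material
12 | 4-(benzyloxy)but-1-yne | C#CCCOCc1ccccc1 | intermediate
13 | lithium acetylide of 12 | [Li]C#CCCOCc1ccccc1 | intermediate (not isolated)
14 | 5-(benzyloxy)pent-2-yn-1-ol | OCC#CCCOCc1ccccc1 | intermediate
15 | benzyl 5-bromopent-3-yn-1-yl ether | BrCC#CCCOCc1ccccc1 | intermediate
16 | lithium enolate of 10 | [Li]OC1=C(C)[C@H](CC[Si](C)(C)c2ccccc2)C2(OCCO2)C=C1 | intermediate (not isolated)
17 | (9S,10S)-9-[5-(benzyloxy)pent-2-yn-1-yl]-9-methyl-10-[2-(dimethylphenylsilyl)ethyl]-1,4-dioxaspiro[4.5]dec-6-en-8-one (methyl cis to silylethyl chain) | O=C1C=CC2(OCCO2)[C@@H](CC[Si](C)(C)c3ccccc3)[C@]1(C)CC#CCCOCc1ccccc1 | intermediate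
18 | 6-[2-(dimethylphenylsilyl)ethyl]-7-(5-hydroxypentyl)-7-methyl-1,4-dioxaspiro[4.5]decan-8-one (methyl cis to silylethyl chain) | O=C1CCC2(OCCO2)[C@@H](CC[Si](C)(C)c3ccccc3)[C@]1(C)CCCCCO | intermediate
19 | 5-{8-oxo-7-methyl-6-[2-(dimethylphenylsilyl)ethyl]-1,4-dioxaspiro[4.5]decan-7-yl}pentanal | O=C1CCC2(OCCO2)[C@@H](CC[Si](C)(C)c3ccccc3)[C@]1(C)CCCCC=O | intermediate (not isolated)
20 | 8,8-ethylenedioxy-12-(dimethylphenylsilyl)-13,14,15,16,17,18-hexanorlabd-4-en-19-al (9-chain and 10-Me both α) | O=CC1=C2CCC3(OCCO3)[C@@H](CC[Si](C)(C)c4ccccc4)[C@]2(C)CCC1 | intermediate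
21 | 8,8-ethylenedioxy-12-(dimethylphenylsilyl)-13,14,15,16,17-pentanorlabd-5-en-19-al (18-Me β, CHO α) | O=C[C@]1(C)CCC[C@@]2(C)[C@H](CC[Si](C)(C)c3ccccc3)C3(OCCO3)CC=C12 | intermediate (not isolated)
22 | 8,8-ethylenedioxy-12-(dimethylphenylsilyl)-13,14,15,16,17-pentanorlabd-5-en-19-ol (18-Me β, CH2OH α) | OC[C@]1(C)CCC[C@@]2(C)[C@H](CC[Si](C)(C)c3ccccc3)C3(OCCO3)CC=C12 | intermediate
23 | 8,8-ethylenedioxy-12-(dimethylphenylsilyl)-13,14,15,16,17-pentanorlabdan-19-ol, 5-H α (cis-fused) | OC[C@]1(C)CCC[C@@]2(C)[C@H](CC[Si](C)(C)c3ccccc3)C3(OCCO3)CC[C@@H]12 | intermediate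
24 | 19-acetoxy-8,8-ethylenedioxy-12-(dimethylphenylsilyl)-13,14,15,16,17-pentanorlabdane (cis-fused) | CC(=O)OC[C@]1(C)CCC[C@@]2(C)[C@H](CC[Si](C)(C)c3ccccc3)C3(OCCO3)CC[C@@H]12 | intermediate
25 | 19-acetoxy-8,8-ethylenedioxy-13,14,15,16,17-pentanorlabdan-12-ol (cis-fused) | CC(=O)OC[C@]1(C)CCC[C@@]2(C)[C@H](CCO)C3(OCCO3)CC[C@@H]12 | intermediate
26 | 19-acetoxy-8,8-ethylenedioxy-12-iodo-13,14,15,16,17-pentanorlabdane (cis-fused) | CC(=O)OC[C@]1(C)CCC[C@@]2(C)[C@H](CCI)C3(OCCO3)CC[C@@H]12 | intermediate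
27 | 19-acetoxy-12-iodo-13,14,15,16,17-pentanorlabdan-8-one (cis-fused) | CC(=O)OC[C@]1(C)CCC[C@@]2(C)[C@H](CCI)C(=O)CC[C@@H]12 | intermediate (not isolated)
28 | 19-acetoxy-12-iodo-13,14,15,16-tetranorlabd-8(17)-ene (cis-fused) | CC(=O)OC[C@]1(C)CCC[C@@]2(C)[C@H](CCI)C(=C)CC[C@@H]12 | intermediate
29 | furfural | O=Cc1ccco1 | starting material
30 | furan-2(5H)-one | O=C1C=CCO1 | intermediate
31 | trans-3,4-dibromodihydrofuran-2(3H)-one (racemic, one enantiomer drawn) | O=C1OC[C@H](Br)[C@H]1Br | intermediate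
32 | 3-bromofuran-2(5H)-one | O=C1OCC=C1Br | intermediate
33 | alkylzinc iodide from 28 (C12–ZnI) | CC(=O)OC[C@]1(C)CCC[C@@]2(C)[C@H](CC[Zn]I)C(=C)CC[C@@H]12 | intermediate (not isolated)
34 | (4R,5R,9R,10S)-19-acetoxylabda-8(17),13-dien-16,15-olide; [(1R,4aS,5R,8aR)-1,4a-dimethyl-6-methylidene-5-[2-(2-oxo-2,5-dihydrofuran-3-yl)ethyl]decahydronaphthalen-1-yl]methyl acetate | CC(=O)OC[C@]1(C)CCC[C@@]2(C)[C@H](CCC3=CCOC3=O)C(=C)CC[C@@H]12 | target

## Step count and weak points

Total step count: 20.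
Longest linear sequence: 13 steps (1, 3, 4, 8–16, 20; the chains through 5–7 or through 2 are equally long).

Steps most likely to fail:

Step 3 (asymmetric conjugate addition). The functionalised mixed diorganozinc may react sluggishly or with low ee on the quinone monoketal. The fallback sets out from dienone 2 and comes back at hydroxy ketone 18. A Rh(I)/(R)-BINAP-catalysed Hayashi–Miyaura 1,4-addition (dioxane–H2O, KOH) of (E)-dimethyl(phenyl)[2-(pinacolboryl)ethenyl]silane F1, made from ethynyl(dimethyl)phenylsilane and pinacolborane with cat. Cp2ZrHCl, gives the alkenyl enone F2. LDA/MeI then gives the methyl ketone F3 and LDA/15 the quaternary enone F4. The hydrogenation conditions of step 9 applied to F4 also saturate the vinylsilane and give 18.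

Step 12 (directed hydrogenation). The trisubstituted alkene lies between two quaternary carbons and hydrogen must be delivered to its more hindered face. The fallback sets out from homoallylic alcohol 22 and comes back at acetate 24. Acetylation gives the Δ5 acetate F5. m-CPBA attacks the β face, anti to the axial 10-Me and 4-CH2OAc, to give the 5β,6β-epoxide F6. BF3·OEt2 at −78 °C opens it at C5 with a 1,2-shift of the 6α-hydrogen onto the α face of C5, giving the cis-fused 6-ketone F7. Its tosylhydrazone F8 is reduced with catecholborane/NaOAc to the methylene compound 24, under conditions mild enough to leave C5 unepimerised.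

Step 20 (Negishi coupling). The α-bromo butenolide may be consumed by reduction or conjugate addition before coupling. The fallback sets out from iodide 28 and comes back at target 34. The lithium enolate (LiHMDS, THF–HMPA, −78 °C) of 3-(phenylsulfanyl)oxolan-2-one F9, made from α-bromo-γ-butyrolactone and thiophenol, is alkylated by 28 to give the sulfide lactone F10. m-CPBA (1 equiv, −78 °C) oxidises sulfur selectively to the sulfoxide F11, and thermolysis in toluene at 110 °C eliminates into the ring to give 34.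

Further compounds
F1 | step 3 | (E)-dimethyl(phenyl)[2-(4,4,5,5-tetramethyl-1,3,2-dioxaborolan-2-yl)ethenyl]silane | C[Si](C)(/C=C/B1OC(C)(C)C(C)(C)O1)c1ccccc1
F2 | step 3 | 10-[(E)-2-(dimethylphenylsilyl)ethenyl]-1,4-dioxaspiro[4.5]dec-6-en-8-one (configuration as in 8) | O=C1C=CC2(OCCO2)[C@@H](/C=C/[Si](C)(C)c3ccccc3)C1
F3 | step 3 | 9-methyl-10-[(E)-2-(dimethylphenylsilyl)ethenyl]-1,4-dioxaspiro[4.5]dec-6-en-8-one (methyl trans to alkenyl) | O=C1C=CC2(OCCO2)[C@@H](/C=C/[Si](C)(C)c3ccccc3)[C@@H]1C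
F4 | step 3 | 9-[5-(benzyloxy)pent-2-yn-1-yl]-9-methyl-10-[(E)-2-(dimethylphenylsilyl)ethenyl]-1,4-dioxaspiro[4.5]dec-6-en-8-one (methyl cis to alkenyl) | O=C1C=CC2(OCCO2)[C@@H](/C=C/[Si](C)(C)c3ccccc3)[C@]1(C)CC#CCCOCc1ccccc1
F5 | step 12 | 19-acetoxy-8,8-ethylenedioxy-12-(dimethylphenylsilyl)-13,14,15,16,17-pentanorlabd-5-ene | CC(=O)OC[C@]1(C)CCC[C@@]2(C)[C@H](CC[Si](C)(C)c3ccccc3)C3(OCCO3)CC=C12
F6 | step 12 | 5β,6β-epoxide of F5 | CC(=O)OC[C@]1(C)CCC[C@@]2(C)[C@H](CC[Si](C)(C)c3ccccc3)C3(OCCO3)C[C@H]4O[C@@]124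
F7 | step 12 | 19-acetoxy-8,8-ethylenedioxy-12-(dimethylphenylsilyl)-13,14,15,16,17-pentanorlabdan-6-one, 5-H α (cis-fused) | CC(=O)OC[C@]1(C)CCC[C@@]2(C)[C@H](CC[Si](C)(C)c3ccccc3)C3(OCCO3)CC(=O)[C@@H]12
F8 | step 12 | tosylhydrazone of F7 | CC(=O)OC[C@]1(C)CCC[C@@]2(C)[C@H](CC[Si](C)(C)c3ccccc3)C3(OCCO3)CC(=NNS(=O)(=O)c3ccc(C)cc3)[C@@H]12
F9 | step 20 | 3-(phenylsulfanyl)oxolan-2-one (racemic) | O=C1OCCC1Sc1ccccc1
F10 | step 20 | 13-(phenylsulfanyl)-13,14-dihydro derivative of 34 (C13 epimers) | CC(=O)OC[C@]1(C)CCC[C@@]2(C)[C@H](CCC3(Sc4ccccc4)CCOC3=O)C(=C)CC[C@@H]12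
F11 | step 20 | sulfoxide of F10 | CC(=O)OC[C@]1(C)CCC[C@@]2(C)[C@H](CCC3(S(=O)c4ccccc4)CCOC3=O)C(=C)CC[C@@H]12
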